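The ten-membered carbocycle C1–C10 is traced back to the six-membered ring of (R)-carvone. The target hides a cyclodec-5-enone: the lactone oxygen on C6 marks a former carbonyl group, the C1–C10 oxirane a former E double bond, C8–C9 is the σ bond midway between them, and the cis C4=C5 bond with its C4 methyl group is the ring alkene of carvone. One anionic [3,3] shift cleaves C1–C6, forms C8–C9, enlarges the ring by four atoms, sets E C1=C10 and hands the carvone stereocentre on to C8. Its precursor is a cyclohexenol with an E-2-alkoxyvinyl group on C6 and, trans to it, the isopropenyl group on C1.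

Key step: step 7

Remark: germacrane numbering of the target is used for all ring compounds (ring C1–C10, lactone carbons C11–C13, C14 = methyl on C10, C15 = methyl on C4). β is the face of the C8 oxygen and α the face of H7. The C3 silyloxy centre is a temporary handle that vanishes in step 20.

Step 1
Reactants: 1 (R)-carvone
Product: 2 (1R,5R)-cis-carveol
Conditions: NaBH4, CeCl3·7H2O, MeOH, −20 °C
Reagents that add atoms: none
Why: Luche reduction gives clean 1,2-addition, and hydride enters axially on the face away from the equatorial isopropenyl group, so the new carbinol centre (later C3) is R and cis to the isopropenyl group.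

Step 2
Reactants: 2 (1R,5R)-cis-carveol
Product: 3 (1R,5R)-cis-carveol tert-butyldimethylsilyl ether
Conditions: TBSCl, imidazole, DMF, rt
Reagents that add atoms: tert-butyldimethylsilyl chloride, CC(C)(C)[Si](C)(C)Cl
Why: Imidazole-catalysed silylation of a secondary allylic alcohol creates no stereocentre and gives an ether that withstands chromium oxidants, organolithiums and KH.

Step 3
Reactants: 3 (1R,5R)-cis-carveol tert-butyldimethylsilyl ether
Product: 4 (4R,6R)-4-(tert-butyldimethylsilyloxy)-3-methyl-6-(prop-1-en-2-yl)cyclohex-2-en-1-one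
Conditions: CrO3, 3,5-dimethylpyrazole, CH2Cl2, −20 °C
Reagents that add atoms: chromium trioxide, O=[Cr](=O)=O
Why: Allylic oxidation with the CrO3–3,5-dimethylpyrazole complex turns the only ring CH2 allylic to the electron-rich trisubstituted alkene into the carbonyl group of the transposed enone, while the bulky silyl ether shields the carbinol C–H, the 1,1-disubstituted isopropenyl group reacts more slowly and the cold, non-basic medium leaves the α-stereocentre (later C1) untouched.

Step 4
Reactants: 5 4-methoxybenzyl alcohol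
Product: 9 ethynyl 4-methoxybenzyl ether, via potassium 4-methoxybenzyl oxide 6 (not isolated), via (E)-1,2-dichlorovinyl ether 7 (not isolated), via lithium alkoxyacetylide 8 (not isolated)
Conditions: KH, THF, 0 °C; Cl2C=CHCl, −50 °C → rt; n-BuLi (2.2 equiv), −78 → −40 °C; MeOH, −78 °C
Reagents that add atoms: trichloroethylene, ClC=C(Cl)Cl
Why: Ynol ether synthesis by addition–elimination, in which the alkoxide adds to dichloroacetylene formed in situ and n-BuLi then effects dehydrochlorination and chlorine–lithium exchange to the acetylide that methanol protonates; the benzyl ynol ether is kept at or below room temperature because it rearranges on heating.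

Step 5
Reactants: 9 ethynyl 4-methoxybenzyl ether
Product: 11 (E)-2-iodoethenyl 4-methoxybenzyl ether, via alkenylzirconocene chloride 10 (not isolated)
Conditions: Cp2Zr(H)Cl, THF, rt, dark; I2, −78 °C; used crude
Reagents that add atoms: iodine, II
Why: Hydrozirconation adds Zr–H syn with zirconium on the terminal, electron-rich carbon, and iodinolysis proceeds with retention, so only the E 2-alkoxyvinyl iodide is expected.

Step 6
Reactants: 11 (E)-2-iodoethenyl 4-methoxybenzyl ether; 4 (4R,6R)-4-(tert-butyldimethylsilyloxy)-3-methyl-6-(prop-1-en-2-yl)cyclohex-2-en-1-one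
Product: 13 (1R,4R,6R)-4-(tert-butyldimethylsilyloxy)-1-[(E)-2-(4-methoxybenzyloxy)ethenyl]-3-methyl-6-(prop-1-en-2-yl)cyclohex-2-en-1-ol, via E-alkenyllithium 12 (not isolated)
Conditions: 11, t-BuLi (2.0 equiv), Et2O, −78 °C, 15 min; then 4, Et2O, −78 °C; H2O
Reagents that add atoms: none
Why: Iodine–lithium exchange with retention gives the E alkenyllithium, which is consumed at −78 °C before anti β-elimination of alkoxide sets in, and 1,2-addition of this bulky sp2 nucleophile to the enone should occur on the face opposite the neighbouring isopropenyl group (equatorial attack), which sets C6 as R with the two alkenyl groups trans and diequatorial.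

Step 7
Reactants: 13 (1R,4R,6R)-4-(tert-butyldimethylsilyloxy)-1-[(E)-2-(4-methoxybenzyloxy)ethenyl]-3-methyl-6-(prop-1-en-2-yl)cyclohex-2-en-1-ol
Product: 16 (2Z,4R,6E,9R)-4-(tert-butyldimethylsilyloxy)-9-(4-methoxybenzyloxy)-3,7-dimethylcyclodeca-2,6-dien-1-one, via potassium alkoxide 14 (not isolated), via ten-membered potassium enolate 15 (not isolated)
Conditions: KH, 18-crown-6, THF, 0 °C → rt; AcOH in THF, −78 °C
Reagents that add atoms: none
Why: KH with 18-crown-6 gives the dissociated alkoxide 14, whose oxyanion weakens the C1–C6 bond, and a concerted [3,3] shift over C8=C7–C6–C1–C10=C9 breaks C1–C6 and joins C8 to C9 to leave enolate 15, which cold acetic acid protonates at C7. This is an anionic oxy-Cope rearrangement of a trans-1,2-dialkenylcyclohexanol, the established four-carbon enlargement to cyclodec-5-enones. The ten-membered ring is not closed by an exo or endo cyclisation but arises by sigmatropic ring expansion, the six-membered ring and the six-centre array sharing the bond that breaks. With both alkenyl groups equatorial the array is a chair fused like a trans-decalin, so C2 sits equatorial and C1=C10 emerges E, while C4=C5 is carried over as the Z ring alkene. C8 is the only new stereocentre: the E enol ether places its oxygen equatorial and the R centre C1 from carvone decides which of the two mirror-image chairs forms, so C9 bonds to one face of C8 and gives 8R as C1 itself becomes planar. The step needs chair over boat and rearrangement over retro-addition or loss of the C8 alkoxide, and the trans-diequatorial arrangement, the E geometry, the crown ether and the in-plane C8–O bond of the nascent enolate should secure this.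

Step 8
Reactants: 16 (2Z,4R,6E,9R)-4-(tert-butyldimethylsilyloxy)-9-(4-methoxybenzyloxy)-3,7-dimethylcyclodeca-2,6-dien-1-one
Product: 18 ethyl 2-[(1R,2R,4E,7R,8Z)-7-(tert-butyldimethylsilyloxy)-2-(4-methoxybenzyloxy)-4,8-dimethyl-10-oxocyclodeca-4,8-dien-1-yl]acetate (7R,8R), via chelated lithium enolate 17 (not isolated)
Conditions: LiN(SiMe3)2, THF, −78 °C; ICH2CO2Et, −78 → −30 °C, no polar cosolvent
Reagents that add atoms: ethyl iodoacetate, CCOC(=O)CI
Why: Kinetic deprotonation on the C7 side gives the cross-conjugated lithium enolate, whose oxygen and the C8 ether oxygen should bind the same lithium ion in a six-membered chelate (the sense of a Fráter–Seebach alkylation), so that the C8–O bond lies in the enolate plane (no β-elimination), C9 blocks the inner face and the iodoacetate enters anti to C9 from the ring periphery, which sets C7 as R, cis to the C8 oxygen.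

Step 9
Reactants: 18 ethyl 2-[(1R,2R,4E,7R,8Z)-7-(tert-butyldimethylsilyloxy)-2-(4-methoxybenzyloxy)-4,8-dimethyl-10-oxocyclodeca-4,8-dien-1-yl]acetate
Product: 19 the corresponding (6S)-allylic alcohol (6β-OH), ethyl ester retained
Conditions: NaBH4, CeCl3·7H2O, MeOH/THF, −78 → −40 °C
Reagents that add atoms: none
Why: Luche 1,2-reduction spares ester and alkenes, and with the C7 side chain nearly eclipsing the carbonyl group hydride should come from the ring periphery anti to C8 (Felkin–Anh sense) to give the 6S alcohol, in which the wide C5–C6–C7–C8 ring torsion keeps hydroxyl and ester apart so that no cis-lactone forms.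

Step 10
Reactants: 19 (6S)-hydroxy ethyl ester
Product: 20 (6S)-hydroxy acid
Conditions: LiOH, THF/H2O, 0 °C → rt; cold 0.5 M HCl to pH 5
Reagents that add atoms: lithium hydroxide, [Li+].[OH-]
Why: Saponification of an unhindered ethyl ester is tolerated by silyl ether, PMB ether and allylic alcohol, and mild cold acidification frees the acid without ionising the allylic alcohol.

Step 11
Reactants: 20 (6S)-hydroxy acid
Product: 21 (3R,6R,7R,8R)-3-(tert-butyldimethylsilyloxy)-8-(4-methoxybenzyloxy)germacra-1(10)E,4Z-dien-6α,12-olide (trans-fused lactone)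
Conditions: PPh3, DIAD, THF, 0 °C
Reagents that add atoms: none
Why: Mitsunobu lactonisation activates the allylic C6 hydroxyl as its oxyphosphonium ion, and the C12 carboxylate displaces it from the open outer face in a 5-exo-tet SN2 closure with inversion, which turns 6S into 6R and gives the trans-fused lactone that the ring torsion favours.

Step 12
Reactants: 21 trans-fused lactone
Product: 25 (3R,6R,7R,8R)-3-(tert-butyldimethylsilyloxy)-8-(4-methoxybenzyloxy)germacra-1(10)E,4Z,11(13)-trien-6α,12-olide, via lithium lactone enolate 22 (not isolated), via Mannich base 23 (not isolated), via trimethylammonium iodide 24 (not isolated)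
Conditions: LiN(iPr)2, THF, −78 °C; Me2N=CH2+ I−, −78 °C → rt; MeI (excess), rt; aq NaHCO3, EtOAc, rt
Reagents that add atoms: Eschenmoser's salt (N,N-dimethylmethyleneiminium iodide), C=[N+](C)C.[I-]
Why: α-Methylenation by Mannich reaction of the lactone enolate, exhaustive methylation and Hofmann-type β-elimination is placed here because no oxirane or C8 ester that the amide base or the enolate could attack is present yet, and the C11 centre formed in passing is destroyed again.

Step 13
Reactants: 25 α-methylene lactone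
Product: 26 (1R,10R)-1β,10α-epoxide of 25
Conditions: mCPBA (1.0 equiv), NaHCO3, CH2Cl2, −20 → 0 °C
Reagents that add atoms: 3-chloroperoxybenzoic acid, OOC(=O)c1cccc(Cl)c1
Why: In this Prilezhaev epoxidation the isolated trisubstituted C1=C10 bond is the most electron-rich alkene (C4=C5 is flanked by two allylic C–O bonds, C11=C13 is conjugated), and in the lactone-locked ring with the C8 oxygen pseudoaxial it shows only its outer face, so syn delivery to the E alkene should give the trans 1R,10R oxirane.

Step 14
Reactants: 26 epoxy lactone PMB ether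
Product: 27 8β-alcohol (PMB removed)
Conditions: DDQ, CH2Cl2/pH 7 buffer, 0 °C
Reagents that add atoms: none
Why: Oxidative PMB cleavage (hydride abstraction from the electron-rich benzylic position, then hydrolysis) runs at neutral pH, leaves C8 untouched and is done before the oxidisable diene exists.

Step 15
Reactants: 28 tiglic acid
Product: 29 (E)-2-methylbut-2-en-1-ol
Conditions: LiAlH4, Et2O, 0 °C → rt; aq NaOH work-up
Reagents that add atoms: none
Why: Hydride reduction of the carboxylic acid with LiAlH4 leaves the trisubstituted E double bond in place.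

Step 16
Reactants: 29 (E)-2-methylbut-2-en-1-ol
Product: 30 (2R,3R)-2,3-epoxy-2-methylbutan-1-ol
Conditions: Ti(OiPr)4 (cat.), D-(−)-diisopropyl tartrate (cat.), t-BuOOH, 4 Å MS, CH2Cl2, −20 °C
Reagents that add atoms: tert-butyl hydroperoxide, CC(C)(C)OO
Why: Sharpless asymmetric epoxidation with the D-tartrate ligand delivers oxygen to the face of the E allylic alcohol that gives the 2R,3R oxirane, and the syn addition keeps the two methyl groups cis.

Step 17
Reactants: 30 (2R,3R)-2,3-epoxy-2-methylbutan-1-ol
Product: 31 (2S,3R)-2,3-epoxy-2-methylbutanoic acid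
Conditions: RuCl3·xH2O (cat.), NaIO4, MeCN/EtOAc/H2O, rt
Reagents that add atoms: water, O
Why: Catalytic RuO4 oxidation takes the primary alcohol through the aldehyde hydrate to the acid without touching the oxirane, so both centres are kept and C2 becomes S only because the priorities change.

Step 18
Reactants: 31 (2S,3R)-2,3-epoxy-2-methylbutanoic acid; 27 8β-alcohol
Product: 33 8β-[(2S,3R)-2,3-epoxy-2-methylbutanoate] of 27, via mixed anhydride 32 (not isolated)
Conditions: 31, 2,4,6-Cl3C6H2COCl, Et3N, toluene, rt; then 27, DMAP, toluene, rt → 40 °C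
Reagents that add atoms: none
Why: In the Yamaguchi esterification DMAP attacks the aliphatic carbonyl group of the mixed anhydride and the acylpyridinium ion acylates the hindered 8β-hydroxyl with retention at C8, while the acid has no α-hydrogen and cannot epimerise.

Step 19
Reactants: 33 epoxy ester silyl ether
Product: 34 3α-alcohol (TBS removed)
Conditions: Bu4NF, AcOH (1:1), THF, 0 °C → rt
Reagents that add atoms: none
Why: Fluoride-induced desilylation buffered with acetic acid stays nearly neutral, which protects the α-methylene lactone from conjugate addition and both oxiranes from opening (attack of O3 on C10 would be a disfavoured 5-endo closure).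

Step 20
Reactants: 34 3α-alcohol
Product: 35 (1R,6R,7R,8R,10R)-1β,10α-epoxy-8β-[(2S,3R)-2,3-epoxy-2-methylbutanoyloxy]germacra-2Z,4Z,11(13)-trien-6α,12-olide (CNP0122107.1)
Conditions: Ph2S[OC(CF3)2Ph]2 (Martin sulfurane), CH2Cl2, −20 °C → rt
Reagents that add atoms: none
Why: Dehydration with Martin sulfurane turns the alcohol into an alkoxysulfonium ion that leaves in an E2-type anti elimination, only C2 carries β-hydrogens, and in the lactone-locked ring the C3–O bond is pseudoaxial and antiperiplanar to one C2–H while the C1–C2–C3–C4 torsion is gauche, so the new double bond can only be Z and lactone, ester and oxiranes are inert to the neutral reagent.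

Compound list
1 | (R)-carvone | CC1=CC[C@H](CC1=O)C(C)=C | starting material
2 | (1R,5R)-cis-carveol | C1C=C(C)[C@H](O)C[C@@H]1C(C)=C | intermediate
3 | (1R,5R)-cis-carveol tert-butyldimethylsilyl ether | C1C=C(C)[C@H](O[Si](C)(C)C(C)(C)C)C[C@@H]1C(C)=C | intermediate
4 | (4R,6R)-4-(tert-butyldimethylsilyloxy)-3-methyl-6-(prop-1-en-2-yl)cyclohex-2-en-1-one | O=C1C=C(C)[C@H](O[Si](C)(C)C(C)(C)C)C[C@@H]1C(C)=C | intermediate
5 | 4-methoxybenzyl alcohol | COc1ccc(CO)cc1 | starting material
6 | potassium 4-methoxybenzyl oxide | COc1ccc(C[O-])cc1.[K+] | intermediate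
7 | (E)-1,2-dichlorovinyl 4-methoxybenzyl ether | COc1ccc(CO/C(Cl)=C\Cl)cc1 | intermediate
8 | lithium (4-methoxybenzyloxy)acetylide | COc1ccc(COC#C[Li])cc1 | intermediate
9 | ethynyl 4-methoxybenzyl ether | COc1ccc(COC#C)cc1 | intermediate
10 | (E)-2-(4-methoxybenzyloxy)ethenylzirconocene chloride | COc1ccc(CO/C=C/[Zr](Cl)(C2C=CC=C2)C2C=CC=C2)cc1 | intermediate
11 | (E)-2-iodoethenyl 4-methoxybenzyl ether | COc1ccc(CO/C=C/I)cc1 | intermediate
12 | (E)-2-(4-methoxybenzyloxy)ethenyllithium | COc1ccc(CO/C=C/[Li])cc1 | intermediate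
13 | (1R,4R,6R)-4-(tert-butyldimethylsilyloxy)-1-[(E)-2-(4-methoxybenzyloxy)ethenyl]-3-methyl-6-(prop-1-en-2-yl)cyclohex-2-en-1-ol | O[C@]1(/C=C/OCc2ccc(OC)cc2)C=C(C)[C@H](O[Si](C)(C)C(C)(C)C)C[C@@H]1C(C)=C | intermediate
14 | potassium alkoxide of 13 | [K+].[O-][C@]1(/C=C/OCc2ccc(OC)cc2)C=C(C)[C@H](O[Si](C)(C)C(C)(C)C)C[C@@H]1C(C)=C | intermediate
15 | potassium enolate of 16 (C6=C7, enolate oxygen cis to C8) | [K+].[O-]/C1=C\[C@H](OCc2ccc(OC)cc2)C/C(C)=C/C[C@@H](O[Si](C)(C)C(C)(C)C)/C(C)=C\1 | intermediate
16 | (2Z,4R,6E,9R)-4-(tert-butyldimethylsilyloxy)-9-(4-methoxybenzyloxy)-3,7-dimethylcyclodeca-2,6-dien-1-one | COc1ccc(CO[C@@H]2C/C(C)=C/C[C@@H](O[Si](C)(C)C(C)(C)C)/C(C)=C\C(=O)C2)cc1 | intermediate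
17 | lithium enolate of 16 (C6=C7, oxygen cis to C8, chelated by O8) | [Li]O/C1=C\[C@H](OCc2ccc(OC)cc2)C/C(C)=C/C[C@@H](O[Si](C)(C)C(C)(C)C)/C(C)=C\1 | intermediate
18 | ethyl 2-[(1R,2R,4E,7R,8Z)-7-(tert-butyldimethylsilyloxy)-2-(4-methoxybenzyloxy)-4,8-dimethyl-10-oxocyclodeca-4,8-dien-1-yl]acetate | COc1ccc(CO[C@@H]2C/C(C)=C/C[C@@H](O[Si](C)(C)C(C)(C)C)/C(C)=C\C(=O)[C@@H]2CC(=O)OCC)cc1 | intermediate
19 | (6S)-hydroxy ethyl ester (6β-OH, 7S, 8R, 3R) | COc1ccc(CO[C@@H]2C/C(C)=C/C[C@@H](O[Si](C)(C)C(C)(C)C)/C(C)=C\[C@H](O)[C@@H]2CC(=O)OCC)cc1 | intermediate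
20 | (6S)-hydroxy acid | COc1ccc(CO[C@@H]2C/C(C)=C/C[C@@H](O[Si](C)(C)C(C)(C)C)/C(C)=C\[C@H](O)[C@@H]2CC(=O)O)cc1 | intermediate
21 | (3R,6R,7R,8R)-3-(tert-butyldimethylsilyloxy)-8-(4-methoxybenzyloxy)germacra-1(10)E,4Z-dien-6α,12-olide | C1C(=O)O[C@@H]2/C=C(C)\[C@H](O[Si](C)(C)C(C)(C)C)C/C=C(C)/C[C@@H](OCc3ccc(OC)cc3)[C@@H]12 | intermediate
22 | lithium enolate of lactone 21 | C1=C(O[Li])O[C@@H]2/C=C(C)\[C@H](O[Si](C)(C)C(C)(C)C)C/C=C(C)/C[C@@H](OCc3ccc(OC)cc3)[C@@H]12 | intermediate
23 | 11-(dimethylaminomethyl) lactone (C11 not controlled) | CN(C)CC1C(=O)O[C@@H]2/C=C(C)\[C@H](O[Si](C)(C)C(C)(C)C)C/C=C(C)/C[C@@H](OCc3ccc(OC)cc3)[C@@H]12 | intermediate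
24 | trimethylammonium iodide of 23 | [I-].C[N+](C)(C)CC1C(=O)O[C@@H]2/C=C(C)\[C@H](O[Si](C)(C)C(C)(C)C)C/C=C(C)/C[C@@H](OCc3ccc(OC)cc3)[C@@H]12 | intermediate
25 | (3R,6R,7R,8R)-3-(tert-butyldimethylsilyloxy)-8-(4-methoxybenzyloxy)germacra-1(10)E,4Z,11(13)-trien-6α,12-olide | C=C1C(=O)O[C@@H]2/C=C(C)\[C@H](O[Si](C)(C)C(C)(C)C)C/C=C(C)/C[C@@H](OCc3ccc(OC)cc3)[C@@H]12 | intermediate
26 | (1R,10R)-1β,10α-epoxide of 25 | C=C1C(=O)O[C@@H]2/C=C(C)\[C@H](O[Si](C)(C)C(C)(C)C)C[C@H]3O[C@]3(C)C[C@@H](OCc3ccc(OC)cc3)[C@@H]12 | intermediate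
27 | 8β-alcohol (1β,10α-epoxy-3α-silyloxy-8β-hydroxygermacra-4Z,11(13)-dien-6α,12-olide) | C=C1C(=O)O[C@@H]2/C=C(C)\[C@H](O[Si](C)(C)C(C)(C)C)C[C@H]3O[C@]3(C)C[C@@H](O)[C@@H]12 | intermediate
28 | tiglic acid | C/C=C(\C)C(=O)O | starting material
29 | (E)-2-methylbut-2-en-1-ol | C/C=C(\C)CO | intermediate
30 | (2R,3R)-2,3-epoxy-2-methylbutan-1-ol | OC[C@@]1(C)O[C@@H]1C | intermediate
31 | (2S,3R)-2,3-epoxy-2-methylbutanoic acid | OC(=O)[C@@]1(C)O[C@@H]1C | intermediate
32 | mixed anhydride of 31 and 2,4,6-trichlorobenzoic acid | Clc1cc(Cl)c(C(=O)OC(=O)[C@@]2(C)O[C@@H]2C)c(Cl)c1 | intermediate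
33 | 8β-[(2S,3R)-2,3-epoxy-2-methylbutanoate] of 27 | C=C1C(=O)O[C@@H]2/C=C(C)\[C@H](O[Si](C)(C)C(C)(C)C)C[C@H]3O[C@]3(C)C[C@@H](OC(=O)[C@@]3(C)O[C@@H]3C)[C@@H]12 | intermediate
34 | 3α-alcohol from 33 | C=C1C(=O)O[C@@H]2/C=C(C)\[C@H](O)C[C@H]3O[C@]3(C)C[C@@H](OC(=O)[C@@]3(C)O[C@@H]3C)[C@@H]12 | intermediate
35 | CNP0122107.1 | C=C1C(=O)O[C@@H]2/C=C(C)\C=C/[C@H]3O[C@]3(C)C[C@@H](OC(=O)[C@@]3(C)O[C@@H]3C)[C@@H]12 | target

Total step count: 20. Longest linear sequence: 15 steps (steps 1–3, 6–14 and 18–20, from (R)-carvone).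

The three steps most likely to fail

Step 8. The enolate may react through its unchelated conformer, in which the other face of C7 is open, so that facial control is lost or reversed. The C8 ether may also be expelled by β-elimination. The fallback reverses the order in which carbon and hydrogen reach C7. It sets out from 16, whose lithium enolate is added to ethyl glyoxylate to give the aldol adduct F1 (mixture at C7 and C11). Mesylation followed by DBU gives the alkylidene keto ester F2, for which either C7=C11 geometry serves. Conjugate reduction with [(Ph3P)CuH]6 in moist toluene touches only this doubly activated alkene. It places hydride on C11 and then a proton on C7 from the ring periphery, so that the same facial bias that would misdirect an alkylation now leaves the side chain on the β face. The fallback returns to the route at 18.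

Step 6. The alkenyllithium may decay by anti β-elimination of lithium 4-methoxybenzyl oxide before it meets the ketone, and the doubly activated α-position of the enone may be enolised. The fallback adds a vinyl anion that has no leaving group and makes the C8–O bond afterwards. It sets out from 4. (E)-1,2-Bis(tributylstannyl)ethene and n-BuLi (THF, −78 °C) give (E)-2-(tributylstannyl)ethenyllithium F3, which adds to 4 with the same facial preference to give the stannylvinyl carbinol F4. Iododestannylation with I2 at 0 °C gives the iodovinyl carbinol F5 with retention. Stereospecific C–O coupling of F5 with alcohol 5 (CuI, 3,4,7,8-tetramethyl-1,10-phenanthroline, Cs2CO3, toluene, 80 °C) returns to the route at 13.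

Step 20. The activated allylic alcohol may ionise, followed by transannular capture by the oxirane oxygen or by allylic substitution instead of loss of a C2 proton. The fallback is a concerted thermal syn elimination that never builds positive charge at C3. It sets out from 34. Thiophenol with catalytic Et3N adds to C13 and masks the methylene lactone as the thiol adduct F6. PhSSPh and PBu3 then replace the C3 hydroxyl with inversion to give the bis-sulfide F7, and mCPBA (2 equiv, −78 °C) gives the bis-sulfoxide F8. Heating in toluene over CaCO3 (about 100 °C) expels benzenesulfenic acid twice. This forms Z C2=C3 (the ring allows only the cis geometry) and restores C11=C13, and the fallback returns to the route at 35.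

Further compounds
F1 | step 8 | glyoxylate aldol adduct of 16 at C7 (C7 and C11 not controlled) | COc1ccc(CO[C@@H]2C/C(C)=C/C[C@@H](O[Si](C)(C)C(C)(C)C)/C(C)=C\C(=O)C2C(O)C(=O)OCC)cc1
F2 | step 8 | 7(11)-alkylidene keto ester (C7=C11 geometry not controlled) | COc1ccc(CO[C@@H]2C/C(C)=C/C[C@@H](O[Si](C)(C)C(C)(C)C)/C(C)=C\C(=O)C2=CC(=O)OCC)cc1
F3 | step 6 | (E)-2-(tributylstannyl)ethenyllithium | [Li]/C=C/[Sn](CCCC)(CCCC)CCCC
F4 | step 6 | (1R,4R,6R)-4-(tert-butyldimethylsilyloxy)-3-methyl-6-(prop-1-en-2-yl)-1-[(E)-2-(tributylstannyl)ethenyl]cyclohex-2-en-1-ol | O[C@]1(/C=C/[Sn](CCCC)(CCCC)CCCC)C=C(C)[C@H](O[Si](C)(C)C(C)(C)C)C[C@@H]1C(C)=C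
F5 | step 6 | (1R,4R,6R)-4-(tert-butyldimethylsilyloxy)-1-[(E)-2-iodoethenyl]-3-methyl-6-(prop-1-en-2-yl)cyclohex-2-en-1-ol | O[C@]1(/C=C/I)C=C(C)[C@H](O[Si](C)(C)C(C)(C)C)C[C@@H]1C(C)=C
F6 | step 20 | 13-phenylthio adduct of 34 (C11 not controlled) | c1ccccc1SCC1C(=O)O[C@@H]2/C=C(C)\[C@H](O)C[C@H]3O[C@]3(C)C[C@@H](OC(=O)[C@@]3(C)O[C@@H]3C)[C@@H]12
F7 | step 20 | 3β,13-bis(phenylthio) compound | c1ccccc1SCC1C(=O)O[C@@H]2/C=C(C)\[C@@H](Sc3ccccc3)C[C@H]3O[C@]3(C)C[C@@H](OC(=O)[C@@]3(C)O[C@@H]3C)[C@@H]12
F8 | step 20 | 3β,13-bis(phenylsulfinyl) compound (sulfur centres not controlled) | c1ccccc1S(=O)CC1C(=O)O[C@@H]2/C=C(C)\[C@@H](S(=O)c3ccccc3)C[C@H]3O[C@]3(C)C[C@@H](OC(=O)[C@@]3(C)O[C@@H]3C)[C@@H]12
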